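**Strategy.** Ring A (the phenol ring: C1–OH, C2–OAr, C5–Br, C6–Br) is not taken from an arene but assembled as a cyclohexane-1,3-dione, because its C1 oxygen and C5 bromine are 1,3-related with the C6 bromine between them and the aryloxy carbon C2 flanks C1. A Michael–Claisen annulation of a mixed tert-butyl ethyl (2,4-dibromophenoxy)malonate with methyl vinyl ketone forms C2–C3 and C6–C1 in one operation. The ethyl ester is the acylating group; the tert-butyl ester is kept so that C2 stays quaternary while C6 is brominated and C5–O is exchanged for bromine, then it is removed with acid and ring A is dehydrogenated.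

Key step: step 3

Remark: the ring A labels C1–C6 follow the target and are used for all intermediates, while systematic names carry their own locants; ring B is the 2,4-dibromophenyl ring. Every sp3 stereocentre on the way is racemic and the target is achiral.

**Step 1**
Reactants: 1 2,4-dibromophenol; 2 tert-butyl bromoacetate
Product: 3 tert-butyl 2-(2,4-dibromophenoxy)acetate
Conditions: K2CO3, acetone, reflux
Reagents that add atoms: none
Why: Williamson ether synthesis, in which the acidic phenol is deprotonated by K2CO3 and the phenoxide displaces bromide from the unhindered, carbonyl-activated primary bromide while the tert-butyl ester stays inert.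

**Step 2**
Reactants: 3 tert-butyl 2-(2,4-dibromophenoxy)acetate; 4 ethyl chloroformate
Product: 5 1-tert-butyl 3-ethyl 2-(2,4-dibromophenoxy)propanedioate (racemic)
Conditions: LiN(SiMe3)2 (2.1 equiv), THF, −78 °C; then 4 (1.0 equiv), −78 → −20 °C; sat. aq NH4Cl
Reagents that add atoms: none
Why: C-acylation of an ester enolate (crossed Claisen-type carboxylation), in which the silylamide base is too weak to metalate ring B, the tert-butyl ester enolate does not self-condense at low temperature, and the second equivalent of base holds the malonate as its enolate so that it is not acylated twice; the new C–H stereocentre is racemic and of no consequence.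

**Step 3**
Reactants: 5 1-tert-butyl 3-ethyl 2-(2,4-dibromophenoxy)propanedioate; 6 methyl vinyl ketone
Product: 8 tert-butyl 1-(2,4-dibromophenoxy)-2,4-dioxocyclohexane-1-carboxylate (racemic), via Michael adduct 7 (not isolated)
Conditions: KOtBu (0.1 equiv), 6 (1.05 equiv), THF, 0 °C; then KOtBu (1.5 equiv), 0 °C → rt; cold 1 M HCl
Reagents that add atoms: none
Why: Catalytic tert-butoxide generates the anion of 5, whose only acidic carbon (future C2) adds 1,4 to 6 to form C2–C3; with a full equivalent of base the ketone of 7 is enolized, its methyl-terminus enolate (C6) attacks the ethyl ester carbonyl (C1), ethoxide leaves and the 1,3-dione is at once deprotonated at C6, which pulls the preceding equilibria forward. The closest known reaction type is the Michael–Claisen (dimedone-type) annulation of malonates with enones. Ring A closes in a 6-(enolexo)-exo-trig mode, the only closure open to the methyl ketone because its internal enolate could form nothing larger than a four-membered ring. The quaternary C2 is the single new stereocentre; nothing controls it, it arises racemic and is flattened on aromatization, so no control is needed. The step needs acylation by the ethyl rather than the tert-butyl ester, which the smaller size and better leaving group of the ethyl ester and the non-nucleophilic base should secure, and the near-stoichiometric charge of 6 keeps the product enolate from a second conjugate addition.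

**Step 4**
Reactants: 8 tert-butyl 1-(2,4-dibromophenoxy)-2,4-dioxocyclohexane-1-carboxylate
Product: 9 tert-butyl 3-bromo-1-(2,4-dibromophenoxy)-4-hydroxy-2-oxocyclohex-3-ene-1-carboxylate (racemic; enol form of the 3-bromo-2,4-dione)
Conditions: NBS (1.0 equiv), CH2Cl2, 0 °C
Reagents that add atoms: N-bromosuccinimide, O=C1CCC(=O)N1Br
Why: Electrophilic bromination of a 1,3-dicarbonyl compound at its central carbon, since only C6 between the C1 and C5 carbonyls is appreciably enolized and one equivalent of NBS in the cold leaves the deactivated ring B and the ester untouched.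

**Step 5**
Reactants: 9 tert-butyl 3-bromo-1-(2,4-dibromophenoxy)-4-hydroxy-2-oxocyclohex-3-ene-1-carboxylate
Product: 10 tert-butyl 3,4-dibromo-1-(2,4-dibromophenoxy)-2-oxocyclohex-3-ene-1-carboxylate (racemic)
Conditions: Ph3PBr2 (1.2 equiv), Et3N (1.3 equiv), MeCN, 0 °C → rt
Reagents that add atoms: dibromotriphenylphosphorane (Ph3PBr2), BrP(Br)(c1ccccc1)(c1ccccc1)c1ccccc1
Why: Conversion of a 1,3-dione into a β-bromo enone with a triphenylphosphine dihalide and an amine base (enol phosphonium salt, then addition–elimination of bromide), in which the quaternary C2 with its aryloxy and ester groups shields the C1 carbonyl so that activation and bromide attack are expected at the remote C5, and the buffered medium spares the tert-butyl ester.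

**Step 6**
Reactants: 10 tert-butyl 3,4-dibromo-1-(2,4-dibromophenoxy)-2-oxocyclohex-3-ene-1-carboxylate
Product: 12 2,3-dibromo-6-(2,4-dibromophenoxy)cyclohex-2-en-1-one (racemic), via keto acid 11 (not isolated)
Conditions: TFA, CH2Cl2, rt; evaporate; toluene, 70 °C
Reagents that add atoms: none
Why: Acidolysis of the tert-butyl ester with loss of isobutene followed by thermal decarboxylation of the β-keto acid through its cyclic six-membered transition state, under conditions free of water and nucleophiles that could attack the vinylogous acyl bromide; the C2–H stereocentre formed on ketonization is racemic.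

**Step 7**
Reactants: 12 2,3-dibromo-6-(2,4-dibromophenoxy)cyclohex-2-en-1-one
Product: 13 2,3-dibromo-6-(2,4-dibromophenoxy)phenol
Conditions: DDQ (1.3 equiv), camphorsulfonic acid (cat.), 1,4-dioxane, 90 °C
Reagents that add atoms: none
Why: DDQ dehydrogenation of a cyclohexenone to a phenol, in which acid-promoted enolization toward C2 gives a cyclohexa-1,3-dienol, DDQ abstracts hydride from C3 and loss of the C4 proton aromatizes ring A and removes the last stereocentre, the electron-poor phenol being resistant to further oxidation.

**Compound list**
1 | 2,4-dibromophenol | Oc1ccc(Br)cc1Br | starting material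
2 | tert-butyl bromoacetate | CC(C)(C)OC(=O)CBr | starting material
3 | tert-butyl 2-(2,4-dibromophenoxy)acetate | CC(C)(C)OC(=O)COc1ccc(Br)cc1Br | intermediate
4 | ethyl chloroformate | CCOC(Cl)=O | starting material
5 | 1-tert-butyl 3-ethyl 2-(2,4-dibromophenoxy)propanedioate (racemic) | CCOC(=O)C(Oc1ccc(Br)cc1Br)C(=O)OC(C)(C)C | intermediate
6 | methyl vinyl ketone (but-3-en-2-one) | CC(=O)C=C | starting material
7 | 1-tert-butyl 3-ethyl 2-(2,4-dibromophenoxy)-2-(3-oxobutyl)propanedioate (racemic) | CCOC(=O)C(CCC(C)=O)(Oc1ccc(Br)cc1Br)C(=O)OC(C)(C)C | intermediate (not isolated)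
8 | tert-butyl 1-(2,4-dibromophenoxy)-2,4-dioxocyclohexane-1-carboxylate (racemic) | CC(C)(C)OC(=O)C1(Oc2ccc(Br)cc2Br)CCC(=O)CC1=O | intermediate
9 | tert-butyl 3-bromo-1-(2,4-dibromophenoxy)-4-hydroxy-2-oxocyclohex-3-ene-1-carboxylate (racemic, enol form) | CC(C)(C)OC(=O)C1(Oc2ccc(Br)cc2Br)CCC(O)=C(Br)C1=O | intermediate
10 | tert-butyl 3,4-dibromo-1-(2,4-dibromophenoxy)-2-oxocyclohex-3-ene-1-carboxylate (racemic) | CC(C)(C)OC(=O)C1(Oc2ccc(Br)cc2Br)CCC(Br)=C(Br)C1=O | intermediate
11 | 3,4-dibromo-1-(2,4-dibromophenoxy)-2-oxocyclohex-3-ene-1-carboxylic acid (racemic) | OC(=O)C1(Oc2ccc(Br)cc2Br)CCC(Br)=C(Br)C1=O | intermediate (not isolated)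
12 | 2,3-dibromo-6-(2,4-dibromophenoxy)cyclohex-2-en-1-one (racemic) | O=C1C(Br)=C(Br)CCC1Oc1ccc(Br)cc1Br | intermediate
13 | 2,3-dibromo-6-(2,4-dibromophenoxy)phenol | Oc1c(Oc2ccc(Br)cc2Br)ccc(Br)c1Br | target

**Total step count:** 7. **Longest linear sequence:** 7 steps (the route is fully linear from 1).

**Steps most likely to fail**

Step 3. Anionic oligomerization of the enone, or reversal of the conjugate addition under the strongly basic conditions of the ring closure, may outrun the acylation. The fallback sets out from 5 and replaces the conjugate addition by an alkylation with a masked ketone. The sodium enolate of 5 (NaH, DMF, 50 °C) is alkylated with commercial 2-(2-bromoethyl)-2-methyl-1,3-dioxolane to give 1-tert-butyl 3-ethyl 2-(2,4-dibromophenoxy)-2-[2-(2-methyl-1,3-dioxolan-2-yl)ethyl]propanedioate F1. Its ketal is cleaved with pyridinium p-toluenesulfonate in wet acetone at reflux, which the tert-butyl ester should survive. This brings the fallback back to the route at 7, now isolated, which is closed separately under kinetic enolization (LiN(SiMe3)2, THF, −78 → 0 °C) to 8.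

Step 5. The hindered, weakly nucleophilic bromo-enolate may be activated too slowly at oxygen, or its C6 bromine may be transferred to the reagent and lost. The fallback sets out from 8 and inverts the order of the two bromine introductions. Ph3PBr2 and Et3N in MeCN should convert 8, with the same steric bias from quaternary C2, into tert-butyl 4-bromo-1-(2,4-dibromophenoxy)-2-oxocyclohex-3-ene-1-carboxylate F2. Bromine (CH2Cl2, 0 °C) then adds across C5=C6 to give tert-butyl 3,4,4-tribromo-1-(2,4-dibromophenoxy)-2-oxocyclohexane-1-carboxylate F3, and Et3N removes HBr in the same flask (enone α-bromination by addition–elimination). The fallback returns to the route at 10.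

Step 7. Dienolization and hydride abstraction on the electron-poor dibromo enone may be sluggish, so that hydrolysis of the vinylogous acyl bromide or over-oxidation competes at the high temperature. The fallback sets out from 12 and uses selenoxide elimination at low temperature. Kinetic deprotonation at C2 (LiN(SiMe3)2, THF, −78 °C) and trapping with PhSeBr should give 2,3-dibromo-6-(2,4-dibromophenoxy)-6-(phenylselanyl)cyclohex-2-en-1-one F4. H2O2 with pyridine in CH2Cl2 at 0 °C oxidizes it to 6-(benzeneseleninyl)-2,3-dibromo-6-(2,4-dibromophenoxy)cyclohex-2-en-1-one F5. Syn elimination toward C3 and tautomerization of the resulting dienone then return to the route at 13.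

**Further compounds**
F1 | step 3 | 1-tert-butyl 3-ethyl 2-(2,4-dibromophenoxy)-2-[2-(2-methyl-1,3-dioxolan-2-yl)ethyl]propanedioate (racemic) | CCOC(=O)C(CCC1(C)OCCO1)(Oc1ccc(Br)cc1Br)C(=O)OC(C)(C)C
F2 | step 5 | tert-butyl 4-bromo-1-(2,4-dibromophenoxy)-2-oxocyclohex-3-ene-1-carboxylate (racemic) | CC(C)(C)OC(=O)C1(Oc2ccc(Br)cc2Br)CCC(Br)=CC1=O
F3 | step 5 | tert-butyl 3,4,4-tribromo-1-(2,4-dibromophenoxy)-2-oxocyclohexane-1-carboxylate (mixture of racemic diastereomers) | CC(C)(C)OC(=O)C1(Oc2ccc(Br)cc2Br)CCC(Br)(Br)C(Br)C1=O
F4 | step 7 | 2,3-dibromo-6-(2,4-dibromophenoxy)-6-(phenylselanyl)cyclohex-2-en-1-one (racemic) | O=C1C(Br)=C(Br)CCC1(Oc1ccc(Br)cc1Br)[Se]c1ccccc1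
F5 | step 7 | 6-(benzeneseleninyl)-2,3-dibromo-6-(2,4-dibromophenoxy)cyclohex-2-en-1-one | O=C1C(Br)=C(Br)CCC1(Oc1ccc(Br)cc1Br)[Se](=O)c1ccccc1
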